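**Retrosynthetic overview**
1. End game: the target comes from its tri-O-benzyl ether. That ether comes from the same oxolane with CHO in place of the C3 methyl group (CHO → CH2OH → CH2OMs → CH3, then hydrogenolysis of three benzyl ethers).
2. Key disconnection: O1–C5 and C2–C3 of the oxolane are cut in one operation. O1=C2 becomes the carbonyl group of a 3-substituted 4-(benzyloxy)benzaldehyde. C3–C4–C5 becomes a cyclopropane (CHO on C3, CH3 on C4, aryl on C5). The five-membered ring is therefore made by a two-atom ring expansion, a formal (3+2), of a three-membered ring.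
3. Enabling feature: oxolane atoms C2 and C5 are both O-bound and benzylic to para-oxygenated benzene rings (cation-stabilising). C3 carries a one-carbon substituent that can be held at the aldehyde level (anion-stabilising). C5(+)/C3(−) is thus the zwitterion of a donor–acceptor cyclopropane, and only C4 has to be stored as a stereocentre.
4. Fragments: the cyclopropane comes from (E)-4-benzyloxycinnamyl alcohol and an ethylidene zinc carbenoid under a chiral dioxaborolane, then oxidation. The aldehyde partner comes from a stereodefined (E)-α-methylstilbene (borylcupration, Suzuki–Miyaura), Ir-catalysed asymmetric hydrogenation for the remote (R)-centre, then Br → CHO.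
5. Ring order: cyclopropane (step 3), then the oxolane grown out of it (step 11). All benzene rings are bought.

Key step: step 11

Assumption: the sense of induction in steps 3 and 9 is taken from the parent substrates, (E)-cinnamyl alcohol and (E)-α-methylstilbene. If 3 or 11 respond in the opposite sense, the mirror-image ligand is used.

**Step 1**
Reactants: 1 4-(benzyloxy)benzaldehyde
Product: 2 ethyl (E)-3-[4-(benzyloxy)phenyl]prop-2-enoate
Conditions: (EtO)2P(O)CH2CO2Et, NaH, THF, 0 °C to rt
Reagents that add atoms: triethyl phosphonoacetate CCOC(=O)CP(=O)(OCC)OCC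
Why: Horner–Wadsworth–Emmons olefination of an aromatic aldehyde with a stabilised phosphonate anion, which should give the (E)-enoate.

**Step 2**
Reactants: 2 ethyl (E)-3-[4-(benzyloxy)phenyl]prop-2-enoate
Product: 3 (E)-3-[4-(benzyloxy)phenyl]prop-2-en-1-ol
Conditions: DIBAL-H (2.2 equiv), CH2Cl2, −78 °C; aq Rochelle salt
Reagents that add atoms: none
Why: 1,2-reduction of an α,β-unsaturated ester with DIBAL-H, which leaves the alkene geometry and the benzyl ether untouched.

**Step 3**
Reactants: 3 (E)-3-[4-(benzyloxy)phenyl]prop-2-en-1-ol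
Product: 4 {(1S,2S,3R)-2-[4-(benzyloxy)phenyl]-3-methylcyclopropyl}methanol (CH2OH trans to aryl and to methyl; aryl and methyl cis)
Conditions: Et2Zn, CH3CHI2, (4R,5R)-2-butyl-N,N,N',N'-tetramethyl-1,3,2-dioxaborolane-4,5-dicarboxamide (1.2 equiv), CH2Cl2, −10 °C to rt; aq NH4Cl; chromatography to a single diastereomer
Reagents that add atoms: 1,1-diiodoethane CC(I)I
Why: Hydroxyl-directed Simmons–Smith-type cyclopropanation with a substituted zinc carbenoid, in which the zinc alkoxide bound to the chiral dioxaborolane receives the ethylidene unit on one alkene face (sets C1 and C2, trans from the E-alkene) and the carbenoid methyl group points away from the CH2O–Zn/boronate complex (sets C3, methyl anti to CH2OH and hence cis to the aryl group).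

**Step 4**
Reactants: 4 {(1S,2S,3R)-2-[4-(benzyloxy)phenyl]-3-methylcyclopropyl}methanol
Product: 5 (1S,2S,3R)-2-[4-(benzyloxy)phenyl]-3-methylcyclopropane-1-carbaldehyde
Conditions: TPAP (5 mol %), NMO, 4 Å MS, CH2Cl2, rt
Reagents that add atoms: none
Why: Ley–Griffith oxidation under neutral, non-aqueous conditions stops at the aldehyde and should neither open the electron-rich cyclopropane nor epimerise C1, whose formyl group is already trans to both neighbours.

**Step 5**
Reactants: 6 4-bromo-2-iodophenol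
Product: 7 1-(benzyloxy)-4-bromo-2-iodobenzene
Conditions: BnBr, K2CO3, DMF, rt
Reagents that add atoms: benzyl bromide BrCc1ccccc1
Why: Williamson ether synthesis on a phenoxide, with both carbon–halogen bonds inert to K2CO3.

**Step 6**
Reactants: 8 1-(benzyloxy)-4-iodobenzene
Product: 9 1-(benzyloxy)-4-(prop-1-yn-1-yl)benzene
Conditions: propyne (1 M in THF), PdCl2(PPh3)2 (2 mol %), CuI (4 mol %), Et3N, rt, closed flask
Reagents that add atoms: propyne CC#C
Why: Sonogashira coupling of an aryl iodide with a terminal alkyne at room temperature.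

**Step 7**
Reactants: 9 1-(benzyloxy)-4-(prop-1-yn-1-yl)benzene
Product: 10 2-{(Z)-1-[4-(benzyloxy)phenyl]prop-1-en-2-yl}-4,4,5,5-tetramethyl-1,3,2-dioxaborolane (aryl and boron trans)
Conditions: B2pin2, CuCl (5 mol %), P(p-tol)3 (6 mol %), NaOtBu (15 mol %), MeOH (2 equiv), THF, rt
Reagents that add atoms: bis(pinacolato)diboron CC1(C)OB(OC1(C)C)B1OC(C)(C)C(C)(C)O1
Why: Copper-catalysed syn-borylcupration/protodemetalation (formal hydroboration) of a 1-arylpropyne, in which copper goes to the aryl-bearing carbon and boron to the methyl-bearing carbon, so that one regio- and stereoisomer should result.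

**Step 8**
Reactants: 7 1-(benzyloxy)-4-bromo-2-iodobenzene; 10 2-{(Z)-1-[4-(benzyloxy)phenyl]prop-1-en-2-yl}-4,4,5,5-tetramethyl-1,3,2-dioxaborolane
Product: 11 1-(benzyloxy)-2-{(E)-1-[4-(benzyloxy)phenyl]prop-1-en-2-yl}-4-bromobenzene
Conditions: Pd(PPh3)4 (3 mol %), K3PO4, 1,4-dioxane/H2O, 60 °C
Reagents that add atoms: none
Why: Suzuki–Miyaura coupling with retention of the alkene geometry, in which oxidative addition should occur at the C–I bond of 7 well before the C–Br bond para to the donor oxygen.

**Step 9**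
Reactants: 11 1-(benzyloxy)-2-{(E)-1-[4-(benzyloxy)phenyl]prop-1-en-2-yl}-4-bromobenzene
Product: 12 1-(benzyloxy)-2-{(2R)-1-[4-(benzyloxy)phenyl]propan-2-yl}-4-bromobenzene
Conditions: [Ir(cod){(S)-4-tert-butyl-2-[2-(di-o-tolylphosphanyl)phenyl]-4,5-dihydrooxazole}]BArF (1 mol %), H2 (50 bar), CH2Cl2, rt
Reagents that add atoms: none
Why: Iridium/N,P-ligand catalysed asymmetric hydrogenation of an unfunctionalised trisubstituted alkene, for which (E)-α-methylstilbenes are the standard substrate class; the ligand quadrant that has to take up the vinylic hydrogen fixes the face of H2 delivery and sets the (R)-centre, while aryl bromide and benzyl ethers are inert to this homogeneous catalyst.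

**Step 10**
Reactants: 12 1-(benzyloxy)-2-{(2R)-1-[4-(benzyloxy)phenyl]propan-2-yl}-4-bromobenzene
Product: 14 4-(benzyloxy)-3-{(2R)-1-[4-(benzyloxy)phenyl]propan-2-yl}benzaldehyde, via aryllithium 13 (not isolated)
Conditions: n-BuLi, THF, −78 °C; DMF, −78 to 0 °C; H2O
Reagents that add atoms: N,N-dimethylformamide CN(C)C=O; n-butyllithium [Li]CCCC (lithium of 13 only)
Why: Bromine–lithium exchange, faster at −78 °C than benzylic deprotonation, followed by formylation of the aryllithium with DMF (Bouveault-type aldehyde synthesis), which does not touch the benzylic stereocentre.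

**Step 11**
Reactants: 5 (1S,2S,3R)-2-[4-(benzyloxy)phenyl]-3-methylcyclopropane-1-carbaldehyde (1.3 equiv); 14 4-(benzyloxy)-3-{(2R)-1-[4-(benzyloxy)phenyl]propan-2-yl}benzaldehyde
Product: 15 (2R,3R,4S,5S)-2-(4-(benzyloxy)-3-{(2R)-1-[4-(benzyloxy)phenyl]propan-2-yl}phenyl)-5-[4-(benzyloxy)phenyl]-4-methyloxolane-3-carbaldehyde (2,3-trans, 3,4-cis, 4,5-trans, 2,5-cis)
Conditions: TiCl2(OiPr)2 (1.1 equiv, from TiCl4 + Ti(OiPr)4), 4 Å MS, CH2Cl2, −78 to −20 °C; sat. aq NaHCO3
Reagents that add atoms: none
Why: Proposed new method: Ti(IV) binds the formyl oxygen of 5 and the push–pull C1–C2 bond (formyl acceptor on C1, 4-benzyloxyphenyl donor on C2) heterolyses to a titanium enolate/4-alkoxybenzyl cation pair; the carbonyl oxygen of the electron-rich aldehyde 14 captures C2 opposite to the departing C1 (or the free cation anti to the neighbouring methyl group, both giving the 4,5-trans relation), and the enolate carbon then closes onto the aryl-stabilised oxocarbenium ion, so that C=O is inserted into the three-membered ring (3 → 5 ring atoms). The closest known reaction types are the Lewis-acid (3+2) annulation of 2-arylcyclopropane-1,1-diesters with aldehydes, which models the C–O-forming half, and the [1,3] O-to-C ring contraction of 4,5-dihydro-1,3-dioxepins to oxolane-3-carbaldehydes, which passes through exactly this enolate/oxocarbenium pair, models the C–C-forming half and is associated with the 2,3-trans-3,4-cis outcome under chlorotitanium alkoxides; what is new is the single formyl acceptor. The oxolane closes by a 5-(enolexo)-endo-trig aldol-type attack on the (E)-oxocarbenium ion through an envelope with both aryl groups and the C4 methyl group pseudo-equatorial. C4 is carried over unchanged from C3 of 5 and is the only stored stereocentre: it sets C5 (aryl anti to methyl), C4 and C5 together set C2 (2,4-trans and 2,5-cis, one and the same outcome), and C3 places its formyl group anti to the large C2 aryl and syn to the small C4 methyl, the arrangement that enolisation should also favour. The step is stereoconvergent, because epimers of 5 at C1 or C2, the benzylic chloride from chloride opening, the Cloke–Wilson dihydrofuran and any O-closed dioxepin should re-ionise under the same Lewis acid and drain into the irreversibly C–C-closed product. It needs cleavage of C1–C2 and not C1–C3, secured by the donor aryl standing on C2 only, and capture by 14 and not by the formyl group of a second molecule of 5, secured by the para-alkoxy conjugation that makes 14 the better O-nucleophile and gives the better stabilised oxocarbenium ion.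

**Step 12**
Reactants: 15 (2R,3R,4S,5S)-oxolane-3-carbaldehyde described in step 11
Product: 16 [(2R,3S,4S,5S)-2-(4-(benzyloxy)-3-{(2R)-1-[4-(benzyloxy)phenyl]propan-2-yl}phenyl)-5-[4-(benzyloxy)phenyl]-4-methyloxolan-3-yl]methanol
Conditions: NaBH4, MeOH/THF, 0 °C
Reagents that add atoms: none
Why: Chemoselective borohydride reduction of the aldehyde, fast enough at 0 °C to avoid enolisation at C3 (the descriptor at C3 changes by priority only).

**Step 13**
Reactants: 16 [(2R,3S,4S,5S)-…-4-methyloxolan-3-yl]methanol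
Product: 17 [(2R,3S,4S,5S)-2-(4-(benzyloxy)-3-{(2R)-1-[4-(benzyloxy)phenyl]propan-2-yl}phenyl)-5-[4-(benzyloxy)phenyl]-4-methyloxolan-3-yl]methyl methanesulfonate
Conditions: MsCl, Et3N, CH2Cl2, 0 °C
Reagents that add atoms: methanesulfonyl chloride CS(=O)(=O)Cl
Why: Sulfonylation of a primary alcohol, with no stereocentre involved.

**Step 14**
Reactants: 17 [(2R,3S,4S,5S)-…-4-methyloxolan-3-yl]methyl methanesulfonate
Product: 18 (2R,3R,4S,5S)-2-(4-(benzyloxy)-3-{(2R)-1-[4-(benzyloxy)phenyl]propan-2-yl}phenyl)-5-[4-(benzyloxy)phenyl]-3,4-dimethyloxolane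
Conditions: LiBHEt3, THF, 0 °C to rt
Reagents that add atoms: none
Why: SN2 displacement of a primary mesylate by the strongly nucleophilic hydride LiBHEt3, the standard CH2OH → CH3 sequence for oxolane lignans, to which aryl benzyl ethers and the ring C–O bonds are inert.

**Step 15**
Reactants: 18 (2R,3R,4S,5S)-tri-O-benzyl-3,4-dimethyloxolane
Product: 19 (2R,3R,4S,5S)-2-{4-hydroxy-3-[(2R)-1-(4-hydroxyphenyl)propan-2-yl]phenyl}-5-(4-hydroxyphenyl)-3,4-dimethyloxolane (target)
Conditions: H2 (1 atm), 10 % Pd/C, EtOAc/MeOH, rt, stopped after uptake of 3 equiv H2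
Reagents that add atoms: none
Why: Catalytic hydrogenolysis, in which aryl benzyl ethers are cleaved much faster than the hindered secondary benzylic C–O bonds of the oxolane, so that all five stereocentres should remain untouched.

**Compound list**
1 | 4-(benzyloxy)benzaldehyde | O=Cc1ccc(OCc2ccccc2)cc1 | starting material
2 | ethyl (E)-3-[4-(benzyloxy)phenyl]prop-2-enoate | CCOC(=O)/C=C/c1ccc(OCc2ccccc2)cc1 | intermediate
3 | (E)-3-[4-(benzyloxy)phenyl]prop-2-en-1-ol | OC/C=C/c1ccc(OCc2ccccc2)cc1 | intermediate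
4 | {(1S,2S,3R)-2-[4-(benzyloxy)phenyl]-3-methylcyclopropyl}methanol | OC[C@H]1[C@H](C)[C@@H]1c1ccc(OCc2ccccc2)cc1 | intermediate
5 | (1S,2S,3R)-2-[4-(benzyloxy)phenyl]-3-methylcyclopropane-1-carbaldehyde | O=C[C@H]1[C@H](C)[C@@H]1c1ccc(OCc2ccccc2)cc1 | intermediate
6 | 4-bromo-2-iodophenol | Oc1ccc(Br)cc1I | starting material
7 | 1-(benzyloxy)-4-bromo-2-iodobenzene | Brc1ccc(OCc2ccccc2)c(I)c1 | intermediate
8 | 1-(benzyloxy)-4-iodobenzene | Ic1ccc(OCc2ccccc2)cc1 | starting material
9 | 1-(benzyloxy)-4-(prop-1-yn-1-yl)benzene | CC#Cc1ccc(OCc2ccccc2)cc1 | intermediate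
10 | 2-{(Z)-1-[4-(benzyloxy)phenyl]prop-1-en-2-yl}-4,4,5,5-tetramethyl-1,3,2-dioxaborolane | C/C(B1OC(C)(C)C(C)(C)O1)=C\c1ccc(OCc2ccccc2)cc1 | intermediate
11 | 1-(benzyloxy)-2-{(E)-1-[4-(benzyloxy)phenyl]prop-1-en-2-yl}-4-bromobenzene | C/C(c1cc(Br)ccc1OCc1ccccc1)=C\c1ccc(OCc2ccccc2)cc1 | intermediate
12 | 1-(benzyloxy)-2-{(2R)-1-[4-(benzyloxy)phenyl]propan-2-yl}-4-bromobenzene | Brc1ccc(OCc2ccccc2)c([C@H](C)Cc2ccc(OCc3ccccc3)cc2)c1 | intermediate
13 | (4-(benzyloxy)-3-{(2R)-1-[4-(benzyloxy)phenyl]propan-2-yl}phenyl)lithium | [Li]c1ccc(OCc2ccccc2)c([C@H](C)Cc2ccc(OCc3ccccc3)cc2)c1 | intermediate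
14 | 4-(benzyloxy)-3-{(2R)-1-[4-(benzyloxy)phenyl]propan-2-yl}benzaldehyde | O=Cc1ccc(OCc2ccccc2)c([C@H](C)Cc2ccc(OCc3ccccc3)cc2)c1 | intermediate
15 | (2R,3R,4S,5S)-2-(4-(benzyloxy)-3-{(2R)-1-[4-(benzyloxy)phenyl]propan-2-yl}phenyl)-5-[4-(benzyloxy)phenyl]-4-methyloxolane-3-carbaldehyde | O=C[C@@H]1[C@H](C)[C@@H](c2ccc(OCc3ccccc3)cc2)O[C@H]1c1ccc(OCc2ccccc2)c([C@H](C)Cc2ccc(OCc3ccccc3)cc2)c1 | intermediate
16 | [(2R,3S,4S,5S)-2-(4-(benzyloxy)-3-{(2R)-1-[4-(benzyloxy)phenyl]propan-2-yl}phenyl)-5-[4-(benzyloxy)phenyl]-4-methyloxolan-3-yl]methanol | OC[C@@H]1[C@H](C)[C@@H](c2ccc(OCc3ccccc3)cc2)O[C@H]1c1ccc(OCc2ccccc2)c([C@H](C)Cc2ccc(OCc3ccccc3)cc2)c1 | intermediate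
17 | [(2R,3S,4S,5S)-2-(4-(benzyloxy)-3-{(2R)-1-[4-(benzyloxy)phenyl]propan-2-yl}phenyl)-5-[4-(benzyloxy)phenyl]-4-methyloxolan-3-yl]methyl methanesulfonate | CS(=O)(=O)OC[C@@H]1[C@H](C)[C@@H](c2ccc(OCc3ccccc3)cc2)O[C@H]1c1ccc(OCc2ccccc2)c([C@H](C)Cc2ccc(OCc3ccccc3)cc2)c1 | intermediate
18 | (2R,3R,4S,5S)-2-(4-(benzyloxy)-3-{(2R)-1-[4-(benzyloxy)phenyl]propan-2-yl}phenyl)-5-[4-(benzyloxy)phenyl]-3,4-dimethyloxolane | C[C@@H]1[C@H](C)[C@@H](c2ccc(OCc3ccccc3)cc2)O[C@H]1c1ccc(OCc2ccccc2)c([C@H](C)Cc2ccc(OCc3ccccc3)cc2)c1 | intermediate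
19 | (2R,3R,4S,5S)-2-{4-hydroxy-3-[(2R)-1-(4-hydroxyphenyl)propan-2-yl]phenyl}-5-(4-hydroxyphenyl)-3,4-dimethyloxolane | C[C@@H]1[C@H](C)[C@@H](c2ccc(O)cc2)O[C@H]1c1ccc(O)c([C@H](C)Cc2ccc(O)cc2)c1 | target

**Step count**
- Total step count: 15.
- Longest linear sequence: 10 (steps 6–15).

**Steps most likely to fail**

**Step 11.**
- What may go wrong: a cyclopropane with a single acceptor may be polarised too weakly while the Lewis acid is tied up by the more basic aldehyde 14. Ionisation would then need temperatures at which three processes compete: 1,2-hydride shift to the open-chain enal, irreversible Cloke–Wilson isomerisation, and aldol self-condensation of the enolisable product. Control at C3 would erode.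
- Fallback (known chemistry): the same two-atom ring expansion is run on the classical 1,1-diester. It sets out from 1 and 14 and comes back at 16.
- Z-selective Wittig olefination of 1 (EtPPh3Br, NaHMDS, THF, −78 °C) gives (Z)-1-(benzyloxy)-4-(prop-1-en-1-yl)benzene F1.
- Copper(I)/bis(oxazoline)-catalysed malonate-carbene transfer from the phenyliodonium ylide of dimethyl malonate is known for 1,2-disubstituted styrenes and is stereospecific for the alkene geometry. It gives dimethyl (2R,3R)-2-[4-(benzyloxy)phenyl]-3-methylcyclopropane-1,1-dicarboxylate F2 (aryl and methyl cis).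
- Sn(OTf)2- or AlCl3-promoted (3+2) annulation of F2 with 14 proceeds with inversion at the donor carbon. It gives dimethyl (2S,4S,5S)-2-(4-(benzyloxy)-3-{(2R)-1-[4-(benzyloxy)phenyl]propan-2-yl}phenyl)-5-[4-(benzyloxy)phenyl]-4-methyloxolane-3,3-dicarboxylate F3 (2,5-cis, 4,5-trans).
- Krapcho demethoxycarbonylation (LiCl, wet DMSO, 150 °C), with NaOMe equilibration of the ester-bearing centre, gives the 2,3-trans methyl (2R,3R,4S,5S)-oxolane-3-carboxylate F4.
- LiAlH4 reduction of F4 gives 16.

**Step 9.**
- What may go wrong: the ortho-benzyloxy group twists the aryl ring out of the alkene plane and crowds the cationic iridium centre. This can lead to slow turnover, acid-induced E/Z isomerisation before reduction, and lower facial selectivity.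
- Fallback: the centre is set by C–B bond formation on a 1,1-disubstituted alkene instead. It sets out from 7 (and uses 8) and comes back at 12.
- Iodide-selective Suzuki–Miyaura coupling of 7 with isopropenylboronic acid pinacol ester gives 1-(benzyloxy)-4-bromo-2-(prop-1-en-2-yl)benzene F5.
- Cobalt- (iminopyridine-oxazoline ligand) or NHC–copper-catalysed enantioselective anti-Markovnikov hydroboration with HBpin gives 2-{(2R)-2-[2-(benzyloxy)-5-bromophenyl]propyl}-4,4,5,5-tetramethyl-1,3,2-dioxaborolane F6.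
- B-alkyl Suzuki–Miyaura coupling of F6 with the aryl iodide 8 (Pd/RuPhos, K3PO4, toluene/H2O) does not touch the β-stereocentre and gives 12.

**Step 3.**
- What may go wrong: the 1-iodoethylzinc carbenoid is less reactive and less stable than the parent reagent. Possible results are incomplete conversion, lower anti/syn and facial selectivity, and ZnI2-induced ionisation of the electron-rich cinnamyl alcohol.
- Fallback: the three ring carbons are partitioned differently, so the sensitive cinnamyl alcohol is avoided. It sets out from 1 and comes back at 4.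
- Condensation of 1 with TsNHNH2 gives N'-[(E)-4-(benzyloxy)benzylidene]-4-methylbenzenesulfonohydrazide F7.
- Mild Bamford–Stevens elimination (NaOMe) gives 1-(benzyloxy)-4-(diazomethyl)benzene F8.
- F8 with ZnI2 gives the aryl-substituted zinc carbenoid {[4-(benzyloxy)phenyl](iodo)methyl}zinc iodide F9.
- F9 cyclopropanates the zinc alkoxide of commercial (E)-but-2-en-1-ol in the presence of the (4S,5S)-dioxaborolane. The mirror-image ligand is needed because alkene carbon and carbenoid carbon have changed places. The aryl group ends anti to CH2OH, which gives 4.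

**Further compounds**
F1 | step 11 | (Z)-1-(benzyloxy)-4-(prop-1-en-1-yl)benzene | C/C=C\c1ccc(OCc2ccccc2)cc1
F2 | step 11 | dimethyl (2R,3R)-2-[4-(benzyloxy)phenyl]-3-methylcyclopropane-1,1-dicarboxylate | COC(=O)C1(C(=O)OC)[C@H](C)[C@@H]1c1ccc(OCc2ccccc2)cc1
F3 | step 11 | dimethyl (2S,4S,5S)-2-(4-(benzyloxy)-3-{(2R)-1-[4-(benzyloxy)phenyl]propan-2-yl}phenyl)-5-[4-(benzyloxy)phenyl]-4-methyloxolane-3,3-dicarboxylate | COC(=O)C1(C(=O)OC)[C@H](C)[C@@H](c2ccc(OCc3ccccc3)cc2)O[C@H]1c1ccc(OCc2ccccc2)c([C@H](C)Cc2ccc(OCc3ccccc3)cc2)c1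
F4 | step 11 | methyl (2R,3R,4S,5S)-2-(4-(benzyloxy)-3-{(2R)-1-[4-(benzyloxy)phenyl]propan-2-yl}phenyl)-5-[4-(benzyloxy)phenyl]-4-methyloxolane-3-carboxylate | COC(=O)[C@@H]1[C@H](C)[C@@H](c2ccc(OCc3ccccc3)cc2)O[C@H]1c1ccc(OCc2ccccc2)c([C@H](C)Cc2ccc(OCc3ccccc3)cc2)c1
F5 | step 9 | 1-(benzyloxy)-4-bromo-2-(prop-1-en-2-yl)benzene | C=C(C)c1cc(Br)ccc1OCc1ccccc1
F6 | step 9 | 2-{(2R)-2-[2-(benzyloxy)-5-bromophenyl]propyl}-4,4,5,5-tetramethyl-1,3,2-dioxaborolane | Brc1ccc(OCc2ccccc2)c([C@H](C)CB2OC(C)(C)C(C)(C)O2)c1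
F7 | step 3 | N'-[(E)-4-(benzyloxy)benzylidene]-4-methylbenzenesulfonohydrazide | Cc1ccc(cc1)S(=O)(=O)N/N=C/c1ccc(OCc2ccccc2)cc1
F8 | step 3 | 1-(benzyloxy)-4-(diazomethyl)benzene | [N-]=[N+]=Cc1ccc(OCc2ccccc2)cc1
F9 | step 3 | {[4-(benzyloxy)phenyl](iodo)methyl}zinc iodide | I[Zn]C(I)c1ccc(OCc2ccccc2)cc1
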